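Target 10 is a drim-7-en-11-yl unit (decalin rings A and B, drimane numbering) on C5′ of methyl 2,3,4-trihydroxybenzoate (aromatic ring C). The last step only removes three O-acetyl groups (10 ⇒ 9).
Key disconnection (9 ⇒ 6): C9–C10 of ring B and C4–C5 of ring A are opened together, and the C7=C8 alkene is read as the mark of a C8 cation that lost H-7. This leads back to an achiral, acyclic (2E,6E)-farnesyl arene and copies the presumed biosynthesis.
Enabling feature: rings A and B carry the head-to-tail isoprenoid pattern (gem-dimethyl C4, methyl-bearing C10 and C8 in 1,5-relation), the trans-anti array H-5α/10β-CH3/H-9α, and the C7=C8 alkene next to the methyl-bearing C8 in ring B. This is exactly what a chair–chair fold of an E,E-triene delivers.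
6 ⇒ C5′–C11 bond: Negishi allyl–aryl coupling of the arylzinc made from iodide 3 with farnesyl bromide 4. 3 ⇒ 1 by ring iodination and peracetylation.
Order of rings: ring C is bought, ring A closes first and ring B last, both within step 4.

Key step: step 4

Assumption: drimane numbering (C1–C10 decalin, C11 benzylic CH2, C12 methyl on C8) and primed arene numbers are used; of the two accessible antipodes of the BINOL-derived acid, the one used is that which folds a farnesyl-type triene into the 5S,10S series.

Step 1
Reactants: 1 methyl 2,3,4-trihydroxybenzoate
Product: 2 methyl 2,3,4-trihydroxy-5-iodobenzoate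
Conditions: NIS (1.0 equiv), CF3CO2H (10 mol %), MeCN, 0 °C, dark
Reagents that add atoms: N-iodosuccinimide, O=C1CCC(=O)N1I
Why: Electrophilic aromatic iodination should go to C5, which is para to the 2-OH and ortho to the 4-OH, whereas C6 is flanked by the ester and activated only by the 3-OH, and the acidic medium disfavours oxidation of the pyrogallol ring to a quinone.

Step 2
Reactants: 2 methyl 2,3,4-trihydroxy-5-iodobenzoate
Product: 3 methyl 2,3,4-triacetoxy-5-iodobenzoate
Conditions: Ac2O (4 equiv), DMAP (5 mol %), pyridine, 0 °C to rt
Reagents that add atoms: acetic anhydride, CC(=O)OC(C)=O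
Why: DMAP-catalysed O-acylation of all three phenols (the hydrogen-bonded 2-OH included) installs groups that tolerate organozinc chemistry, draw electron density away from the ring and its oxygens for step 4, and leave again under mild methanolysis.

Step 3
Reactants: 3 methyl 2,3,4-triacetoxy-5-iodobenzoate; 4 (2E,6E)-farnesyl bromide
Product: 6 methyl 2,3,4-triacetoxy-5-[(2E,6E)-3,7,11-trimethyldodeca-2,6,10-trien-1-yl]benzoate, via arylzinc iodide 5 (not isolated)
Conditions: Zn dust, LiCl, THF, 40 °C; then 4, Pd(PPh3)4 (3 mol %), THF, 0 °C to rt
Reagents that add atoms: (2E,6E)-farnesyl bromide 4, CC(C)=CCC/C(C)=C/CC/C(C)=C/CBr; zinc, [Zn] (held only in 5)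
Why: LiCl-promoted direct insertion of zinc into the electron-poor aryl iodide tolerates the four ester groups, and the Negishi coupling through a π-allylpalladium intermediate should form the C5′–C11 bond at the unsubstituted allyl terminus with retention of the 2E geometry, where copper catalysis would favour the branched SN2′ product.

Step 4
Reactants: 6 methyl 2,3,4-triacetoxy-5-[(2E,6E)-farnesyl]benzoate
Product: 9 methyl 2,3,4-triacetoxy-5-{[(1S,4aS,8aS)-2,5,5,8a-tetramethyl-1,4,4a,5,6,7,8,8a-octahydronaphthalen-1-yl]methyl}benzoate, via monocyclic C10 cation 7 (not isolated), via bicyclic C8 cation 8 (not isolated)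
Conditions: chiral imidodiphosphorimidate (IDPi) acid HN[P(=NSO2C6F5)(O2C20H10Ar2)]2 (BINOL backbone, Ar = 9,9-dimethylfluoren-2-yl at C3 and C3′; 5 mol %), (CF3)3COH/CH2Cl2, 0 °C
Reagents that add atoms: none
Why: Proposed new method: the confined chiral acid protonates C3 of the terminal isopropylidene alkene of 6, the C4 cation is attacked by C5 of the central E-alkene (ring A, 6-endo-trig, limiting structure 7), the C10 cation by C9 of the benzyl-bearing E-alkene (ring B, 6-endo-trig, limiting structure 8, the last ring of the skeleton), and the catalyst anion takes the axial H-7α, so that the event is a proton-neutral cycloisomerisation that should make two C–C bonds, two rings, three stereocentres and the C7=C8 alkene. The closest known reaction types are the imidodiphosphorimidate-catalysed asymmetric cyclisation of homofarnesol-type trienes in perfluorinated alcohols, the proton-initiated cyclisation of farnesyl arenes by BINOL·SnCl4 or BINOL·SbCl5 acids, and the FSO3H cyclisation of (2E,6E)-farnesyl acetate to drim-7-en-11-yl acetate; new is the union of catalyst-controlled enantioselection with termination by regioselective proton loss instead of capture by a heteroatom or an arene. C5 is set by the catalyst, whose chiral anion pocket should admit only one of the two mirror-image chair–chair folds and so fix the face of the C5=C10 alkene that meets C4. C10 and C9 are then set by the substrate, since antiperiplanar addition across the two E-alkenes in the chair–chair array (Stork–Eschenmoser rule) gives the trans ring fusion (H-5α, 10β-CH3) and the equatorial 9β-CH2Ar group. The step needs site-selective initiation, secured by the terminal alkene being the least hindered of the three and the one that reaches the bottom of the pocket, and it needs a silent arene, secured by the three O-acetyl groups and the CO2Me group, which make O-4′ (chroman closure at C8) and C-6′ (indane closure at C8) too poor as nucleophiles. It also needs Δ7 regioselection, which rests on fast re-protonation of any exocyclic Δ8(12) isomer back to 8, on the A1,3 strain among CH2Ar, the C12 methyl and C1 that slows loss of H-9, and on the low temperature and the bulk of the bicyclic product, which keep the hindered C7=C8 alkene out of the acid pocket.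

Step 5
Reactants: 9 methyl 2,3,4-triacetoxy-5-(drim-7-en-11-yl)benzoate
Product: 10 methyl 2,3,4-trihydroxy-5-{[(1S,4aS,8aS)-2,5,5,8a-tetramethyl-1,4,4a,5,6,7,8,8a-octahydronaphthalen-1-yl]methyl}benzoate (target)
Conditions: K2CO3 (0.5 equiv), degassed MeOH, argon, 0 °C; then pH 5 citrate buffer
Reagents that add atoms: none
Why: Base-catalysed transesterification (methanolysis) of the activated aryl acetates is far faster than any reaction of the methyl ester, whose exchange in methanol is degenerate, it touches neither the trisubstituted alkene nor a stereocentre, and exclusion of oxygen with a weakly acidic quench protects the pyrogallol and avoids closure of O-4′ onto C8.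

Compound list
1 | methyl 2,3,4-trihydroxybenzoate | COC(=O)c1ccc(O)c(O)c1O | starting material
2 | methyl 2,3,4-trihydroxy-5-iodobenzoate | COC(=O)c1cc(I)c(O)c(O)c1O | intermediate
3 | methyl 2,3,4-triacetoxy-5-iodobenzoate | COC(=O)c1cc(I)c(OC(C)=O)c(OC(C)=O)c1OC(C)=O | intermediate
4 | (2E,6E)-farnesyl bromide | CC(C)=CCC/C(C)=C/CC/C(C)=C/CBr | starting material
5 | [2,3,4-triacetoxy-5-(methoxycarbonyl)phenyl]zinc iodide (not isolated) | COC(=O)c1cc([Zn]I)c(OC(C)=O)c(OC(C)=O)c1OC(C)=O | intermediate
6 | methyl 2,3,4-triacetoxy-5-[(2E,6E)-farnesyl]benzoate | COC(=O)c1cc(C/C=C(\C)CC/C=C(\C)CCC=C(C)C)c(OC(C)=O)c(OC(C)=O)c1OC(C)=O | intermediate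
7 | monocyclic tertiary C10 cation, ring A closed, C5 configured as in 9 (not isolated) | COC(=O)c1cc(C/C=C(\C)CC[C@H]2C(C)(C)CCC[C+]2C)c(OC(C)=O)c(OC(C)=O)c1OC(C)=O | intermediate
8 | bicyclic tertiary C8 cation, rings A and B closed, C5, C9 and C10 configured as in 9 (not isolated) | COC(=O)c1cc(C[C@H]2[C+](C)CC[C@H]3C(C)(C)CCC[C@]23C)c(OC(C)=O)c(OC(C)=O)c1OC(C)=O | intermediate
9 | methyl 2,3,4-triacetoxy-5-{[(1S,4aS,8aS)-2,5,5,8a-tetramethyl-1,4,4a,5,6,7,8,8a-octahydronaphthalen-1-yl]methyl}benzoate | COC(=O)c1cc(C[C@H]2C(C)=CC[C@H]3C(C)(C)CCC[C@]23C)c(OC(C)=O)c(OC(C)=O)c1OC(C)=O | intermediate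
10 | methyl 2,3,4-trihydroxy-5-{[(1S,4aS,8aS)-2,5,5,8a-tetramethyl-1,4,4a,5,6,7,8,8a-octahydronaphthalen-1-yl]methyl}benzoate | COC(=O)c1cc(C[C@H]2C(C)=CC[C@H]3C(C)(C)CCC[C@]23C)c(O)c(O)c1O | target

Total step count: 5. Longest linear sequence: 5 steps (1 to 10); 4 is bought.

Steps most likely to fail

**Step 4.**
- What may go wrong: the cascade may stop after ring A through early proton loss. Cation 8 may be deprotonated without regiocontrol. The product alkene may be re-protonated and drift to the tetrasubstituted position. The ion pair may also discriminate the two chair–chair folds poorly.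
- Fallback: this uses known chemistry only (terpene pool plus Negishi alkyl–aryl coupling), sets out from 3 and comes back at 9.
- Purchased (−)-drimenol F1 is turned by an Appel reaction (I2, PPh3, imidazole, toluene, 60 °C) into drim-7-en-11-yl iodide F2.
- Zinc dust and LiCl in THF then convert it into drim-7-en-11-ylzinc iodide F3.
- Coupling of F3 with 3 under Pd(OAc)2/SPhos in THF should give 9.
- The acetates and the ester tolerate the alkylzinc. Ring B, its alkene and the three stereocentres then come from the terpene pool, at the price of giving up the cyclisation.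

**Step 3.**
- What may go wrong: zinc insertion may stall on the crowded iodide or be accompanied by acetyl transfer. The π-allylpalladium intermediate may leak to the branched isomer or lose the 2E geometry.
- Fallback: this reverses the polarity of the coupling (Stille coupling), sets out from 3 and 4 and comes back at 6.
- Compound 4 and Bu3SnLi (THF, −78 °C) give tributyl[(2E,6E)-farnesyl]stannane F4.
- F4 is coupled with 3 as the electrophile under Pd2(dba)3/AsPh3 in DMF at 60 °C.
- No aryl-metal species is needed, and the acetates see only neutral conditions.

**Step 1.**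
- What may go wrong: the electrophilic iodine source may oxidise the pyrogallol ring instead of substituting it, or a second iodination at C6 may set in.
- Fallback: this avoids halogen and metal altogether (Friedel–Crafts-type ortho-C-allylation), sets out from 1 and comes back at 6, bypassing steps 1 to 3.
- Compound 1 and purchased (2E,6E)-farnesol F5 are heated on acidic Al2O3 in ClCH2CH2Cl. C5 is the only free position ortho to a phenolic OH, so this should give methyl 5-[(2E,6E)-farnesyl]-2,3,4-trihydroxybenzoate F6.
- Peracetylation of F6 (Ac2O, DMAP, pyridine) then gives 6.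

Further compounds
F1 | step 4 | (−)-drimenol (purchased) | OC[C@H]1C(C)=CC[C@H]2C(C)(C)CCC[C@]12C
F2 | step 4 | drim-7-en-11-yl iodide (configuration of F1) | IC[C@H]1C(C)=CC[C@H]2C(C)(C)CCC[C@]12C
F3 | step 4 | drim-7-en-11-ylzinc iodide (configuration of F1) | I[Zn]C[C@H]1C(C)=CC[C@H]2C(C)(C)CCC[C@]12C
F4 | step 3 | tributyl[(2E,6E)-farnesyl]stannane | CCCC[Sn](CCCC)(CCCC)C/C=C(\C)CC/C=C(\C)CCC=C(C)C
F5 | step 1 | (2E,6E)-farnesol (purchased) | CC(C)=CCC/C(C)=C/CC/C(C)=C/CO
F6 | step 1 | methyl 5-[(2E,6E)-farnesyl]-2,3,4-trihydroxybenzoate | COC(=O)c1cc(C/C=C(\C)CC/C=C(\C)CCC=C(C)C)c(O)c(O)c1O
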